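The constants are those of an exercise; no experiment stands behind them.

The flask is closed and stirred: solid reagent feeds coupling partner into solution, where it either couples at the catalyst or decomposes.

    starting material + free catalyst ⇌ catalyst intermediate A (K1 = 1.7 M⁻¹, k1 = 11 M⁻¹ s⁻¹)
    coupling partner + catalyst intermediate A → catalyst intermediate B (k2 = 20 M⁻¹ s⁻¹)
    catalyst intermediate B → by-product + catalyst intermediate C (k3 = 23 s⁻¹)
    catalyst intermediate C ⇌ free catalyst + target (K4 = 0.21 M, k4 = 13 s⁻¹)
    solid reagent ⇌ coupling partner, rate k5*(cs5 - [coupling partner]) while solid is left; crystals form when [coupling partner] > cs5 (cs5 = 0.090 M, k5 = 0.0028 s⁻¹)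
    coupling partner → decomposed reagent (k6 = 0.0013 s⁻¹)

| setting | ochre | green |
|---|---|---|
| starting material | 0.20 M | 0.20 M |
| solid reagent | 0.240 M | 0.240 M |
| free catalyst | 0.40 mM | 0.40 mM |
| time | 30 min | 60 min |

* which of these there is most of at the end, counted by the starting material in it, ochre (starting material / catalyst intermediate A / target / catalyst intermediate C)
* which of these there is most of at the end, counted by the starting material in it, green (starting material / catalyst intermediate A / target / catalyst intermediate C)
* how much there is at the end of the one of these that leads, in percent of the starting material charged: ochre
* how much there is at the end of the one of these that leads, in percent of the starting material charged: green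

I ask what share of the dissolved coupling partner couples. Catalyst intermediate A falls back at 6.47 s⁻¹, faster than it goes on even at the solubility, 1.80 s⁻¹. So I hold the first step at equilibrium, and the last step too. Catalyst intermediate A then holds a fraction of the catalyst: K₁[starting material], divided by the sum of one, K₁[starting material] and [target]/K₄.

Coupling against decomposition gives Φ = k₂ × catalyst × that fraction / k₆. This is the coupling number, a selectivity factor. At the start:

Φ = 1.56, so the coupling share, Φ divided by one plus Φ, = 61.0%

Taken at face value, that gives target x = 73.2% of the starting material. But target ties up catalyst, so I put x back, reckon the closing Φ and use the mean of opening and closing shares: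

x = 73.2%: Φ = 0.314, new x = 50.9%
x = 50.9%: Φ = 0.622, new x = 59.6%
x = 59.6%: Φ = 0.496, new x = 56.5%

One number is not enough: Φ has no clock. Dissolving against both losses holds coupling partner near 0.0411 M, and the solid then lasts 29.2 min. In ochre that is shorter than the run, but the dissolved partner is still waiting at the end, so I get target 49.4% and starting material 50.6%, barely ahead. In green the partner lives 8.57 min, shorter than the time remaining, so I commit to target at 56.5%.

The forecast names starting material at 53% for ochre and target at 53% for green, warning that “the crossover is close enough”. It has the same leaders as mine, with a lower green figure.

The flask gives starting material at 54.3% in ochre and target at 54.6% in green.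

In green at 60.0 min, decomposition uses coupling partner 1.8 times as fast as coupling does. That reads as Φ = 0.564, between my 0.622 and 0.496. A neighbour of green, charged with 0.680 mM of free catalyst, opens at Φ = 2.65. That neighbour ends with target at 66.2%, which gives a closing Φ = 0.690, and the mean share returns target at 68.1%.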